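**Assumption:** the SMILES cannot encode the only stereoelement, the C5–C1′ biaryl axis. I take the target as the (M)-atropisomer, drawn as described at Step 11. The antipodal catalyst in Step 11 gives (P) by the same route.

## Retrosynthetic overview

1. The obvious aryl–aryl cross-coupling (or lactone-bridged coupling) is not used. C5–C1′ starts life as an ordinary aryl–carbonyl bond.
2. Key step: the substituted naphthalene ring (C1′–C4′) is closed around a diaryl ketone by a catalytic atroposelective arene-forming aldol condensation. This single step creates the ring, the 4′-OH and the axis. The 2′-CHO it leaves is then reduced to 2′-CH3.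
3. The ketoaldehyde precursor comes from a diol by double oxidation and alkene cleavage. The diol comes from an isoquinoline-5-carbaldehyde and an aryllithium made from 2-bromo-6-methoxybenzaldehyde and butenylMgBr.
4. The isoquinoline-5-carbaldehyde comes from C5 bromination and formylation of the isoquinoline. The isoquinoline comes from an o-alkynylacetophenone and NH3, which traces back to 1-bromo-3,5-dimethoxybenzene.
5. Ring order: both benzene rings are bought, then the pyridine ring is formed (Step 4), then the naphthalene carbocycle with the axis (Step 11).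

## Route

**Step 1**
Reactants: 1, 1-bromo-3,5-dimethoxybenzene
Product: 2, 1-(2-bromo-4,6-dimethoxyphenyl)ethan-1-one
Conditions: AcCl, SnCl4, CH2Cl2, 0 °C → rt
Reagents that add atoms: acetyl chloride, CC(=O)Cl
Why: Friedel–Crafts acylation goes to C2 (ortho to one OMe, para to the other), which is less crowded than C4 between the two OMe groups, and the mild Lewis acid avoids ortho-demethylation.

**Step 2**
Reactants: 3, prop-2-yn-1-ol
Product: 4, triisopropyl(prop-2-yn-1-yloxy)silane
Conditions: TIPSCl, imidazole, CH2Cl2, rt
Reagents that add atoms: TIPSCl, CC(C)[Si](Cl)(C(C)C)C(C)C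
Why: Standard O-silylation, with TIPS chosen because it survives hot NH3/MeOH, organolithiums, oxidants and hydrides and is removed by fluoride at the end.

**Step 3**
Reactants: 2, 1-(2-bromo-4,6-dimethoxyphenyl)ethan-1-one; 4, triisopropyl(prop-2-yn-1-yloxy)silane
Product: 5, 1-[2,4-dimethoxy-6-(3-{[tri(propan-2-yl)silyl]oxy}prop-1-yn-1-yl)phenyl]ethan-1-one
Conditions: PdCl2(PPh3)2 (3 mol %), CuI (5 mol %), Et3N/DMF, 70 °C
Reagents that add atoms: none (both partners are numbered reactants)
Why: Sonogashira coupling, in which the ortho-acetyl group activates the otherwise electron-rich C–Br bond toward oxidative addition.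

**Step 4**
Reactants: 5, the o-alkynylacetophenone from Step 3
Product: 6, 6,8-dimethoxy-1-methyl-3-{[(triisopropylsilyl)oxy]methyl}isoquinoline
Conditions: NH3 (7 M in MeOH), sealed tube, 120 °C
Reagents that add atoms: ammonia, N
Why: Tandem imination and 6-endo-dig annulation of an o-alkynylaryl ketone, driven by aromatisation, places 1-Me, 3-CH2OTIPS, 6-OMe and 8-OMe without ambiguity.

**Step 5**
Reactants: 6, the isoquinoline from Step 4
Product: 7, 5-bromo-6,8-dimethoxy-1-methyl-3-{[(triisopropylsilyl)oxy]methyl}isoquinoline
Conditions: NBS (1.0 equiv), MeCN, 0 °C, dark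
Reagents that add atoms: N-bromosuccinimide, O=C1CCC(=O)N1Br
Why: Electrophilic aromatic bromination prefers C5, the naphthalene-type α-position (para to 8-OMe, ortho to 6-OMe), over C7 between two OMe groups, and ionic conditions in the dark spare the 1-CH3.

**Step 6**
Reactants: 7, the 5-bromoisoquinoline from Step 5
Product: 8, 6,8-dimethoxy-1-methyl-3-{[(triisopropylsilyl)oxy]methyl}isoquinoline-5-carbaldehyde
Conditions: n-BuLi (1.05 equiv), THF, −78 °C, 5 min; DMF, −78 °C → 0 °C
Reagents that add atoms: N,N-dimethylformamide, CN(C)C=O
Why: Br/Li exchange followed by Bouveault formylation works because exchange at −78 °C outruns deprotonation of the azine methyl group, as with bromopicolines; this carbon becomes C1′.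

**Step 7**
Reactants: 9, 2-bromo-6-methoxybenzaldehyde; 10, but-3-en-1-ylmagnesium bromide
Product: 11, (±)-1-(2-bromo-6-methoxyphenyl)pent-4-en-1-ol
Conditions: THF, 0 °C
Reagents that add atoms: but-3-en-1-ylmagnesium bromide (10), C=CCC[Mg]Br
Why: Grignard 1,2-addition installs C4′, C3′, C2′ and the masked formyl carbon, and the racemic carbinol centre is destroyed in Step 9.

**Step 8**
Reactants: 11, (±)-1-(2-bromo-6-methoxyphenyl)pent-4-en-1-ol; 8, the isoquinoline-5-carbaldehyde from Step 6
Product: 12, {6,8-dimethoxy-1-methyl-3-[(TIPSO)methyl]isoquinolin-5-yl}[2-(1-hydroxypent-4-en-1-yl)-3-methoxyphenyl]methanol (diastereomer mixture)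
Conditions: 11, n-BuLi (2.1 equiv), THF, −78 °C, 30 min; then 8, −78 → −20 °C
Reagents that add atoms: none
Why: Deprotonation and then Br/Li exchange gives an O,C-dilithio species whose aryllithium adds 1,2 to the aldehyde much faster than it deprotonates 1-CH3 or carbolithiates the alkene, and both carbinol centres are erased in Step 9.

**Step 9**
Reactants: 12, the diol from Step 8
Product: 13, 1-{2-[6,8-dimethoxy-1-methyl-3-((TIPSO)methyl)isoquinoline-5-carbonyl]-6-methoxyphenyl}pent-4-en-1-one
Conditions: Dess–Martin periodinane (3 equiv), NaHCO3, CH2Cl2, 0 °C → rt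
Reagents that add atoms: none
Why: Dess–Martin oxidation converts both benzylic carbinols, the buffer keeps the intermediate lactol from dehydrating to an isobenzofuran, and the alkene, silyl ether and isoquinoline are inert.

**Step 10**
Reactants: 13, the diketone from Step 9
Product: 14, 4-{2-[6,8-dimethoxy-1-methyl-3-((TIPSO)methyl)isoquinoline-5-carbonyl]-6-methoxyphenyl}-4-oxobutanal
Conditions: OsO4 (2 mol %), NaIO4 (4 equiv), 2,6-lutidine, dioxane/H2O 3:1, rt
Reagents that add atoms: OsO4, O=[Os](=O)(=O)=O, with NaIO4, [Na+].[O-]I(=O)(=O)=O (source of the new carbonyl O)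
Why: Lemieux–Johnson cleavage touches only the monosubstituted alkene, and lutidine buffering prevents premature racemic aldolisation.

**Step 11 (key step)**
Reactants: 14, the ketoaldehyde from Step 10
Product: 15, (P)-1-{6,8-dimethoxy-1-methyl-3-[(TIPSO)methyl]isoquinolin-5-yl}-4-hydroxy-5-methoxynaphthalene-2-carbaldehyde. To draw it, take a Newman view from the isoquinoline side with C6–OMe up: the 2′-CHO is on the right and the naphthalene benzo ring (C8a′/C8′) is on the left.
Conditions: 5-(pyrrolidin-2-yl)-1H-tetrazole (20 mol %, one enantiomer, chosen for the required face), CHCl3 (0.05 M), 40 °C, 48 h; recrystallise to raise er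
Reagents that add atoms: none (net loss of H2O)
Why: Proposed new method: the aldehyde alone forms an enamine, whose carbon C2′ attacks the tetrazole-H-bonded diaryl ketone C1′ in a 6-enolexo aldol; the Ar–C(=O) rotamers of the ketone interconvert quickly, so the catalyst selects one face of one rotamer (dynamic kinetic resolution); rotation of the di-ortho-substituted isoquinolyl group is frozen in the tertiary carbinol, and irreversible dehydration plus keto→naphthol tautomerisation converts the C1′/C2′ centres into the axis (central-to-axial chirality transfer); the only competing closure, 5-exo aldol of C3′ onto C1′, is reversible and cannot aromatise; the closest known chemistry is the secondary-amine-catalysed atroposelective arene-forming aldol condensation giving 1-arylnaphthalene-2-carbaldehydes, together with proline-type 6-enolexo aldolisation; the new elements are the tetra-ortho-substituted heteroaryl ketone and the 1,4-ketoaldehyde that gives the naphthol directly; the catalyst enantiomer is chosen so that (P)-15 is formed, and this must be confirmed by ECD or X-ray, with both catalyst enantiomers equally available.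

**Step 12**
Reactants: 15, the (P)-biaryl aldehyde from Step 11
Product: 16, (P)-4-{6,8-dimethoxy-1-methyl-3-[(TIPSO)methyl]isoquinolin-5-yl}-3-(hydroxymethyl)-8-methoxynaphthalen-1-ol (same spatial arrangement as 15)
Conditions: NaBH4, THF/MeOH, 0 °C
Reagents that add atoms: none
Why: Borohydride reduces the only remaining carbonyl, and the tetra-ortho-substituted axis is inert at 0 °C.

**Step 13**
Reactants: 16, the (P)-benzylic alcohol from Step 12
Product: 17, (P)-3-(bromomethyl)-4-{6,8-dimethoxy-1-methyl-3-[(TIPSO)methyl]isoquinolin-5-yl}-8-methoxynaphthalen-1-ol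
Conditions: CBr4, PPh3, CH2Cl2, 0 °C; use crude
Reagents that add atoms: carbon tetrabromide, BrC(Br)(Br)Br
Why: The Appel reaction converts only the primary benzylic alcohol, since the naphthol OH, the TIPS ether and the nitrogen flanked by 1-Me and 3-CH2OTIPS do not react on this timescale.

**Step 14**
Reactants: 17, the (P)-benzylic bromide from Step 13
Product: 18, (M)-ancistrobenomine A, 4-[3-(hydroxymethyl)-6,8-dimethoxy-1-methylisoquinolin-5-yl]-8-methoxy-3-methylnaphthalen-1-ol. In the same Newman view as Step 11, the 2′-CH3 is on the right and the benzo ring on the left.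
Conditions: LiBHEt3 (4 equiv), THF, 0 °C; MeOH quench; then TBAF (6 equiv), rt, one pot
Reagents that add atoms: none
Why: SN2 hydride displacement of the benzylic bromide followed by fluoride desilylation gives the target, and the descriptor changes from P to M only because CH3 now ranks below C8a′ in the CIP rules while the geometry is unchanged.

## Compound list

The axis cannot be written in SMILES, so the descriptor is given in the name.

| No. | Name | SMILES | Role |
|---|---|---|---|
| 1 | 1-bromo-3,5-dimethoxybenzene | COc1cc(Br)cc(OC)c1 | starting material |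
| 2 | 1-(2-bromo-4,6-dimethoxyphenyl)ethan-1-one | CC(=O)c1c(Br)cc(OC)cc1OC | intermediate |
| 3 | prop-2-yn-1-ol | C#CCO | starting material |
| 4 | triisopropyl(prop-2-yn-1-yloxy)silane | C#CCO[Si](C(C)C)(C(C)C)C(C)C | intermediate |
| 5 | o-alkynylacetophenone | CC(=O)c1c(C#CCO[Si](C(C)C)(C(C)C)C(C)C)cc(OC)cc1OC | intermediate |
| 6 | 6,8-dimethoxy-1-methyl-3-(TIPSOCH2)isoquinoline | Cc1nc(CO[Si](C(C)C)(C(C)C)C(C)C)cc2cc(OC)cc(OC)c12 | intermediate |
| 7 | 5-bromo derivative of 6 | Cc1nc(CO[Si](C(C)C)(C(C)C)C(C)C)cc2c(Br)c(OC)cc(OC)c12 | intermediate |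
| 8 | isoquinoline-5-carbaldehyde | Cc1nc(CO[Si](C(C)C)(C(C)C)C(C)C)cc2c(C=O)c(OC)cc(OC)c12 | intermediate |
| 9 | 2-bromo-6-methoxybenzaldehyde | COc1cccc(Br)c1C=O | starting material |
| 10 | but-3-en-1-ylmagnesium bromide | C=CCC[Mg]Br | starting material |
| 11 | (±)-1-(2-bromo-6-methoxyphenyl)pent-4-en-1-ol | C=CCCC(O)c1c(Br)cccc1OC | intermediate |
| 12 | diol (diastereomer mixture) | C=CCCC(O)c1c(OC)cccc1C(O)c1c(OC)cc(OC)c2c(C)nc(CO[Si](C(C)C)(C(C)C)C(C)C)cc12 | intermediate |
| 13 | o-diacylbenzene (enone-free diketone) | C=CCCC(=O)c1c(OC)cccc1C(=O)c1c(OC)cc(OC)c2c(C)nc(CO[Si](C(C)C)(C(C)C)C(C)C)cc12 | intermediate |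
| 14 | diketo-aldehyde | O=CCCC(=O)c1c(OC)cccc1C(=O)c1c(OC)cc(OC)c2c(C)nc(CO[Si](C(C)C)(C(C)C)C(C)C)cc12 | intermediate |
| 15 | (P)-biaryl 2′-carbaldehyde | O=Cc1cc(O)c2c(OC)cccc2c1-c1c(OC)cc(OC)c2c(C)nc(CO[Si](C(C)C)(C(C)C)C(C)C)cc12 | intermediate |
| 16 | (P)-2′-hydroxymethyl biaryl | OCc1cc(O)c2c(OC)cccc2c1-c1c(OC)cc(OC)c2c(C)nc(CO[Si](C(C)C)(C(C)C)C(C)C)cc12 | intermediate |
| 17 | (P)-2′-bromomethyl biaryl | BrCc1cc(O)c2c(OC)cccc2c1-c1c(OC)cc(OC)c2c(C)nc(CO[Si](C(C)C)(C(C)C)C(C)C)cc12 | intermediate |
| 18 | (M)-ancistrobenomine A | COc1cc(OC)c2c(C)nc(CO)cc2c1-c1c(C)cc(O)c2c(OC)cccc12 | target |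

## Step count

- Total steps: 14.
- Longest linear sequence: 12 (Steps 1, 3, 4, 5, 6, 8, 9, 10, 11, 12, 13, 14).

## Steps most likely to fail

1. **Step 11.** The di-ortho-substituted, electron-rich ketone may react too slowly. The basic isoquinoline nitrogen may also disturb the bifunctional catalyst and erode the er.
   - Fallback: give up catalytic induction. Close the ring with achiral pyrrolidine·AcOH, since aromatisation still drives it.
   - Resolve rac-15 as its diastereomeric 4′-O-(1S)-camphanates by chromatography or crystallisation. The ester is removed by the hydride in Step 14.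
2. **Step 9.** After the first oxidation the substrate may rest as a lactol, or it may drift to a phthalan or isobenzofuran.
   - Fallback: change the logic. Deliberately dehydrate the mono-oxidised lactol (cat. TsOH) to the 1-alkyl-3-arylisobenzofuran.
   - Cleave that furan with singlet oxygen (O2, TPP, hν; Me2S) to the same diketone 13. The monosubstituted alkene is inert to singlet oxygen.
3. **Step 4.** Imination of the 2,6-disubstituted acetophenone may be slow, or the TIPS group may be lost at 120 °C.
   - Fallback: reverse the order of events. Use AgOTf-promoted 6-endo attack of the carbonyl oxygen on the alkyne to form the 1-methyl-2-benzopyrylium salt.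
   - Then carry out O→N exchange with NH4OAc at or below 60 °C (pyrylium-to-pyridine conversion).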